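## Structural features

The target is a 2,3-dihydro-1-benzofuran: benzene ring A (C3a, C4, C5, C6, C7, C7a) is fused through the C3a–C7a bond to the five-membered oxygen ring B (O1, C2, C3). Ring A carries only three substituents, O1 on C7a, C3 on C3a and the 1-acyloxyethyl chain on C5, so C4, C6 and C7 are CH. C2 (R, bearing the 3-oxoprop-1-en-2-yl group) and C3 (S, bearing the 3-methylbutanoate) are adjacent and trans. The side-chain carbinol carbon (R) and the α-carbon of its 2-methylbutanoate (R) form a second pair, linked through the ester and remote from the ring pair. Both esters sit on benzylic carbons that are ortho (C3, through C3a–C7a) or para (the C5 chain) to O1, so each ionises easily under acid, and loss of the C3 ester together with H-2 would aromatise ring B to a benzofuran. The 2-substituted acrolein is a Michael acceptor whose γ-hydrogen (H-2) is allylic and next to oxygen, so base threatens the same aromatisation, and the α-branched ester can epimerise. The real difficulty is therefore to bring two different labile benzylic esters, a trans C2/C3 pair and a late enal together without acid or base at the end. The key step exploits the substitution pattern of ring A: all six arene carbons can come from three alkynes, two of them tied together by the O1–C2–C3 unit that becomes ring B.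

## Logic of the disconnections

27 ⇒ 25. The C=O bond of the aldehyde is removed first (through 26), leaving a methyl group on the alkene. The enal is the most base- and nucleophile-sensitive part of 27, so it should appear last; every earlier compound then carries only an unconjugated alkene or its precursor. The forward step must oxidise the allylic methyl group and leave the oxygen-bearing allylic C2–H and the two benzylic C–H bonds alone.

25 ⇒ 24 ⇒ 23. The C=C bond of the 2-propenyl group is taken back to a tertiary carbinol and then to its triethylsilyl ether. This corrects the precursor and is not only a protecting-group choice. A 2-propenyl group on the carbon that bears the alkynyloxy group would make the diyne an allyl alkynyl ether, a class expected to rearrange by a [3,3]-sigmatropic shift to a ketene well below room temperature. The alkene therefore cannot exist before ring A is built. The carbon skeleton is unchanged (the same three-carbon branch on C2), and the arrangement in space at C2 is the same, although the descriptor reads S while the oxygenated branch is present. The forward dehydration must go towards a methyl group and not towards C2.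

23 ⇒ 22 ⇒ 21. The C7–H bond is traced back to C7–I and then to C7–Si. Direct protodesilylation needs a strong Brønsted acid, and in 21 the ring oxygen that activates C7 also stabilises benzylic cations at C3 and at the C5 side chain, so acid would solvolyse or scramble both esters. Halodesilylation followed by radical reduction is neutral throughout. The price is one more step; the gain is that no ester and no stereocentre is put at risk.

21 ⇒ 17 + 20. Three ring bonds are cut at once, C3a–C7a, C4–C5 and C6–C7, which opens ring B and ring A and leaves an oxygen-tethered 1,6-diyne and a terminal alkyne. The cut is made here because the three substituents of ring A map onto the three alkynes with nothing left to add, and because C2, C3 and both side-chain stereocentres are already in place and untouched. This is the largest simplification of the route: a bicyclic arene becomes two acyclic pieces of similar size. The forward step must be regioselective (chain at C5), must prefer cross-coupling over dimerisation of 17, and must run near room temperature because the alkynyl ether is thermally labile. The silyl group on the alkynyl ether terminus is kept to secure the regiochemistry.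

20 ⇒ 18 + 19. The ester C–O bond is cut to two commercial enantiopure pieces. The forward esterification must not epimerise the α-branched acid.

17 ⇒ 16 ⇒ 15. The acyl C–O bond and then the C3–C3a bond (carbinol carbon to alkyne carbon) are cut, which removes the second alkyne and one stereocentre and leaves an α-alkoxy aldehyde. Cutting here lets C3 be set from the existing C2 centre. The forward addition must give the anti (3S) carbinol, which is the Felkin–Anh sense for a non-chelating α-oxygen. The acylation must avoid free acid, which adds to alkynyl ethers.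

15 ⇒ 14 ⇒ 11 ⇒ 10 ⇒ 7 + 8. The aldehyde is taken back to a primary alcohol derivative and the O–C(sp) bond is cut; the two alkyne carbons come from 8 by way of a dichlorovinyl ether. The order follows from compatibility. The organolithium step cannot come after the ester or the terminal alkyne. The silyl alkynyl ether tolerates neither fluoride nor DDQ, so the primary protecting group is removed at the stage of 10, and the freed alkoxide is silylated in the same flask as the alkyne. The forward steps need an alkoxide that does not exchange groups with its neighbours and an oxidation that spares an electron-rich alkyne.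

7 ⇒ 5 ⇒ 4 ⇒ 3 ⇒ 1. Protecting groups are stripped and the two C–CH3 bonds of the tertiary carbinol are cut back to an ester. A benzyl-type ether is used on the primary oxygen because a silyl group there would migrate to the neighbouring potassium alkoxide 9; the tertiary silyl ether is the mask for the alkene. 1 supplies C2 in the correct configuration: its ring oxygen becomes O1, its ester carbon becomes the branch and its CH2O carbon becomes C3.

## Other disconnections considered

Alternative 1: The cut runs through C7a–C7 and C3a–C4, so ring A is built onto a finished five-membered oxygen ring from a 2-pyrone. Forward, the cyclic bis(trimethylsilyl) ketene acetal A2, which already contains O1, C2 and C3, would add to methyl coumalate A3 in a [4+2] cycloaddition with inverse electron demand. The bridged adduct would lose CO2 and then Me3SiOH to give the arene A1.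
- In its favour: C2 and C3 are fixed in a small ring before the arene exists. No transition metal and no C7 blocking group are needed. The 2-propenyl group can be carried from the start because no alkynyl ether is involved. On these three points it is better than the chosen plan.
- Against it here: A1 has only an ester at C5, so the (R)-carbinol of the side chain must still be made and acylated, and the silyl ether at C3 must be exchanged for the 3-methylbutanoate, both at benzylic positions activated by O1. The enolate needed to make A2 has a β-silyloxy leaving group and can eliminate. In the aromatisation the C3 oxygen can leave in place of the ketene-acetal oxygen, which would give a benzofuran.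
- Comparison: structurally it forms one ring and two C–C bonds and delivers neither ester, whereas the chosen step forms two rings and three C–C bonds with both esters in place. Mechanistically it is a polar cycloaddition followed by eliminations whose direction must be controlled, whereas the metallacycle route leaves the sp3 centres alone. In step count it should be about equal before its key step and longer after it.

Alternative 2: The cut is the C3–C3a bond; ring A comes from the aryl iodide part of A5, which already carries the C5 side chain, and ring B is closed last. Forward, CrCl2 with catalytic NiCl2 (divalent chromium, Nozaki–Hiyama–Kishi conditions) would turn the aryl iodide of the α-aryloxy aldehyde A5 into an arylchromium species that adds to the aldehyde, giving the trans hydroxy dihydrobenzofuran A4.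
- In its favour: the reaction type is well established and tolerates esters and silyl ethers. C7 is a CH from the start, so no silicon or iodine has to be removed. A4 is one acylation away from 23. On these points it is the better plan, and it would save about three steps after ring closure.
- Against it here: the C3 stereocentre is created in the ring closure under substrate control only. A5 is an epimerisable aldehyde. The O1–C2 bond must first be made by joining a hindered secondary carbinol next to a quaternary carbon to an ortho-iodinated phenol oxygen with clean inversion, which is the weak point. The chromium salt is needed in large excess.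
- Comparison: structurally it closes one ring and creates one stereocentre, where the chosen step closes two rings and creates none. Mechanistically both routes set C3 by a carbonyl addition next to C2 (cyclic here, acyclic in step 9), so on stereocontrol they are equal. In step economy it should be equal or slightly better if the aryl ether can be made in one step.

Alternative 3: The cut is the O1–C2 bond, made by contracting a chroman. Forward, triflation of the C3 hydroxyl of the trans chromanol A7 would trigger backside attack of the ring oxygen on C3. The oxygen would shift from C2 to C3 with inversion, and the tertiary cation left at the former C2 would lose a methyl proton to give A6.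
- In its favour: A7 should be available from the corresponding alkene by catalytic asymmetric epoxidation and opening, so both ring stereocentres have a catalytic source. The alkene is produced directly, so neither a masked tertiary alcohol nor a dehydration is needed, and no C7 blocking group is involved. On these points it is better than the chosen plan.
- Against it here: the triflate has other ways to react (migration of the aryl carbon, hydride shift from C4, simple elimination). The shift needs the conformer with the leaving group anti to the O1–C2 bond, and the cation can also lose the proton at the new C2. Afterwards the silyl ether at C3 must be exchanged for the ester at an acid-sensitive benzylic centre, and the allylic oxidation is still to come.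
- Comparison: structurally it rearranges an existing bicyclic skeleton where the chosen plan assembles it from three alkynes. Mechanistically it is a cationic 1,2-shift with several competing channels against a metal-templated cycloaddition with one regiochemical question. In step economy it is probably the equal of the chosen plan: shorter at the end, but with the C3 ester still to install.

Key step: step 12

Assumption: replacing the 2-propenyl group of the diyne and of the cycloadduct by its 2-(triethylsilyloxy)propan-2-yl precursor is treated as a change of spectator group, since the carbon skeleton and the bonds formed in the key step are the same; 1, 18 and 19 are taken as commercial in enantiopure form.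

Step 1
Reactants: 1 methyl (S)-2,2-dimethyl-1,3-dioxolane-4-carboxylate
Product: 3 (S)-2-(2,2-dimethyl-1,3-dioxolan-4-yl)propan-2-ol, via methyl ketone 2 (not isolated)
Conditions: MeMgBr (3 equiv), THF, 0 °C to rt; aq. NH4Cl
Reagents that add atoms: methylmagnesium bromide, C[Mg]Br
Why: Double Grignard addition to the ester gives the tertiary carbinol whose carbon later becomes the alkene carbon; the stereocentre is not involved and keeps its S descriptor.

Step 2
Reactants: 3 (S)-2-(2,2-dimethyl-1,3-dioxolan-4-yl)propan-2-ol
Product: 4 (S)-2,2-dimethyl-4-[2-(triethylsilyloxy)propan-2-yl]-1,3-dioxolane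
Conditions: Et3SiOTf, 2,6-lutidine, CH2Cl2, −78 to 0 °C
Reagents that add atoms: triethylsilyl trifluoromethanesulfonate, CC[Si](CC)(CC)OS(=O)(=O)C(F)(F)F
Why: Silylation of a hindered tertiary alcohol with a silyl triflate; the silyl ether masks the future 2-propenyl group in a form that cannot undergo a sigmatropic shift and blocks the tertiary oxygen in step 5.

Step 3
Reactants: 4 (S)-2,2-dimethyl-4-[2-(triethylsilyloxy)propan-2-yl]-1,3-dioxolane
Product: 5 (S)-3-methyl-3-(triethylsilyloxy)butane-1,2-diol
Conditions: AcOH/H2O/THF (4:1:1), 40 °C
Reagents that add atoms: none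
Why: Acid-catalysed hydrolysis of a terminal isopropylidene acetal; a tertiary triethylsilyl ether should hydrolyse much more slowly under these conditions.

Step 4
Reactants: 5 (S)-3-methyl-3-(triethylsilyloxy)butane-1,2-diol
Product: 7 (S)-1-[(4-methoxybenzyl)oxy]-3-methyl-3-(triethylsilyloxy)butan-2-ol, via stannylene acetal 6 (not isolated)
Conditions: Bu2SnO, toluene, reflux (−H2O); then 4-MeOC6H4CH2Cl, Bu4NI, 90 °C
Reagents that add atoms: 4-methoxybenzyl chloride, COc1ccc(CCl)cc1
Why: Regioselective O-alkylation of a 1,2-diol through its dibutylstannylene acetal places the ether on the primary oxygen; an ether is used because, unlike a silyl group, it cannot migrate to the neighbouring alkoxide in step 5.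

Step 5
Reactants: 7 (S)-1-[(4-methoxybenzyl)oxy]-3-methyl-3-(triethylsilyloxy)butan-2-ol; 8 trichloroethylene
Product: 10 (S)-2-{[(E)-1,2-dichloroethenyl]oxy}-1-[(4-methoxybenzyl)oxy]-3-methyl-3-(triethylsilyloxy)butane, via potassium alkoxide 9 (not isolated)
Conditions: KH, THF, 0 °C to rt; then 8, −50 °C to rt
Reagents that add atoms: none
Why: The alkoxide removes HCl from 8 to give dichloroacetylene in the flask and then adds to it in anti fashion, giving the (E)-1,2-dichlorovinyl ether (alkoxide addition to a haloalkyne); no bond at the stereocentre is touched.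

Step 6
Reactants: 10 (S)-2-{[(E)-1,2-dichloroethenyl]oxy}-1-[(4-methoxybenzyl)oxy]-3-methyl-3-(triethylsilyloxy)butane
Product: 11 (S)-2-{[(E)-1,2-dichloroethenyl]oxy}-3-methyl-3-(triethylsilyloxy)butan-1-ol
Conditions: DDQ, CH2Cl2/pH 7 buffer, 0 °C to rt
Reagents that add atoms: none
Why: Oxidative cleavage of a 4-methoxybenzyl ether; it is placed here because the electron-poor dichlorovinyl ether is inert to DDQ, whereas the silyl alkynyl ether made next would compete for it.

Step 7
Reactants: 11 (S)-2-{[(E)-1,2-dichloroethenyl]oxy}-3-methyl-3-(triethylsilyloxy)butan-1-ol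
Product: 14 (S)-3-methyl-3-(triethylsilyloxy)-2-[(trimethylsilylethynyl)oxy]-1-(trimethylsilyloxy)butane, via chloroalkynyl ether lithium alkoxide 12 (not isolated), via dilithiated alkynyl ether 13 (not isolated)
Conditions: n-BuLi (3.3 equiv), THF, −78 to −40 °C; then Me3SiCl (3 equiv), −78 to 0 °C
Reagents that add atoms: chlorotrimethylsilane, C[Si](C)(C)Cl
Why: Deprotonation of the hydroxyl, elimination of HCl to the chloroalkynyl ether and chlorine–lithium exchange give the lithium alkynyl ether (dichlorovinyl ether route to alkynyl ethers); the carbanion is C-silylated and the alkoxide O-silylated in the same flask.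

Step 8
Reactants: 14 (S)-3-methyl-3-(triethylsilyloxy)-2-[(trimethylsilylethynyl)oxy]-1-(trimethylsilyloxy)butane
Product: 15 (R)-3-methyl-3-(triethylsilyloxy)-2-[(trimethylsilylethynyl)oxy]butanal
Conditions: (COCl)2, DMSO, CH2Cl2, −78 to −40 °C; then Et3N, −78 to 0 °C; used crude
Reagents that add atoms: none
Why: Swern oxidation applied directly to a primary trimethylsilyl ether, which the chlorosulfonium salt cleaves and oxidises to the aldehyde while the tertiary triethylsilyl ether stays; the descriptor changes to R only through the priority of the new formyl group.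

Step 9
Reactants: 15 (R)-3-methyl-3-(triethylsilyloxy)-2-[(trimethylsilylethynyl)oxy]butanal
Product: 16 (3S,4S)-5-methyl-5-(triethylsilyloxy)-4-[(trimethylsilylethynyl)oxy]hex-1-yn-3-ol
Conditions: HC≡CMgBr, THF, −78 °C; aq. NH4Cl
Reagents that add atoms: ethynylmagnesium bromide, C#C[Mg]Br
Why: Grignard addition under Felkin–Anh (Cornforth) control: the non-chelating alkynyloxy group lies anti to the incoming nucleophile, which passes the α-hydrogen and not the bulky tertiary group, so the 3S carbinol, anti to the C4 oxygen, should predominate; the minor epimer is removed by chromatography.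

Step 10
Reactants: 16 (3S,4S)-5-methyl-5-(triethylsilyloxy)-4-[(trimethylsilylethynyl)oxy]hex-1-yn-3-ol
Product: 17 (3S,4S)-5-methyl-5-(triethylsilyloxy)-4-[(trimethylsilylethynyl)oxy]hex-1-yn-3-yl 3-methylbutanoate
Conditions: (Me2CHCH2CO)2O, Et3N, DMAP (cat.), CH2Cl2, 0 °C to rt
Reagents that add atoms: 3-methylbutanoic anhydride, CC(C)CC(=O)OC(=O)CC(C)C
Why: DMAP-catalysed acylation with an anhydride under basic conditions, so that neither free carboxylic acid nor HCl is present to add to the alkynyl ether.

Step 11
Reactants: 18 (R)-but-3-yn-2-ol; 19 (R)-2-methylbutanoic acid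
Product: 20 (R)-but-3-yn-2-yl (R)-2-methylbutanoate
Conditions: DIC, DMAP (cat.), CH2Cl2, 0 °C
Reagents that add atoms: none
Why: Steglich esterification; no bond to either stereocentre is made or broken, and low temperature with catalytic DMAP limits epimerisation of the α-branched acid.

Step 12
Reactants: 17 (3S,4S)-5-methyl-5-(triethylsilyloxy)-4-[(trimethylsilylethynyl)oxy]hex-1-yn-3-yl 3-methylbutanoate; 20 (R)-but-3-yn-2-yl (R)-2-methylbutanoate
Product: 21 (2S,3S)-5-[(1R)-1-{[(2R)-2-methylbutanoyl]oxy}ethyl]-2-[2-(triethylsilyloxy)propan-2-yl]-7-(trimethylsilyl)-2,3-dihydro-1-benzofuran-3-yl 3-methylbutanoate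
Conditions: Cp*RuCl(cod) (10 mol %), 20 (3 equiv), ClCH2CH2Cl, rt to 40 °C, slow addition of 17
Reagents that add atoms: none
Why: Cp*RuCl(cod), a divalent ruthenium complex, loses cyclooctadiene and binds both alkynes of 17; oxidative cyclisation gives a ruthenacyclopentadiene (formally tetravalent ruthenium), and this closes the five-membered oxygen ring by forming C3a–C7a between the two inner alkyne carbons. Alkyne 20 then inserts and reductive elimination forms C4–C5 and C6–C7, which closes the benzene ring and returns the catalyst. The closest known reaction type is the metal-catalysed [2+2+2] cycloaddition of a tethered 1,6-diyne with a terminal alkyne, established for ynamide diynes that give indolines; the alkynyl ether diyne is the oxygen counterpart. No stereocentre is formed: C2 and C3 lie in the tether and are untouched, and the two stereocentres of 20 are remote from the reacting carbons. The step needs regioselective insertion (chain at C5, not C6): the trimethylsilyl group on the alkynyl ether terminus crowds the C7 side of the metallacycle, so 20 should add at the unsubstituted C4 end with its substituent meta to silicon. It also needs cross-selectivity over dimerisation of 17, secured by slow addition of 17 to an excess of 20, and a temperature at or below 40 °C so that the secondary alkynyl ether does not fragment to a ketene.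

Step 13
Reactants: 21 (2S,3S)-5-[(1R)-1-{[(2R)-2-methylbutanoyl]oxy}ethyl]-2-[2-(triethylsilyloxy)propan-2-yl]-7-(trimethylsilyl)-2,3-dihydro-1-benzofuran-3-yl 3-methylbutanoate
Product: 22 (2S,3S)-7-iodo-5-[(1R)-1-{[(2R)-2-methylbutanoyl]oxy}ethyl]-2-[2-(triethylsilyloxy)propan-2-yl]-2,3-dihydro-1-benzofuran-3-yl 3-methylbutanoate
Conditions: ICl, NaHCO3, CH2Cl2, −78 to 0 °C
Reagents that add atoms: iodine monochloride, ICl
Why: Ipso-iododesilylation of an aryltrimethylsilane, directed to C7 by the ortho ring oxygen and the β-silicon effect; unlike protodesilylation it needs no Brønsted acid, which would ionise the two benzylic esters.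

Step 14
Reactants: 22 (2S,3S)-7-iodo-5-[(1R)-1-{[(2R)-2-methylbutanoyl]oxy}ethyl]-2-[2-(triethylsilyloxy)propan-2-yl]-2,3-dihydro-1-benzofuran-3-yl 3-methylbutanoate
Product: 23 (2S,3S)-5-[(1R)-1-{[(2R)-2-methylbutanoyl]oxy}ethyl]-2-[2-(triethylsilyloxy)propan-2-yl]-2,3-dihydro-1-benzofuran-3-yl 3-methylbutanoate
Conditions: (Me3Si)3SiH, AIBN (cat.), toluene, 80 °C
Reagents that add atoms: none
Why: Radical chain hydrodeiodination of an aryl iodide under neutral conditions; it is run before any alkene is present, so the silane has nothing to add to.

Step 15
Reactants: 23 (2S,3S)-5-[(1R)-1-{[(2R)-2-methylbutanoyl]oxy}ethyl]-2-[2-(triethylsilyloxy)propan-2-yl]-2,3-dihydro-1-benzofuran-3-yl 3-methylbutanoate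
Product: 24 (2S,3S)-2-(2-hydroxypropan-2-yl)-5-[(1R)-1-{[(2R)-2-methylbutanoyl]oxy}ethyl]-2,3-dihydro-1-benzofuran-3-yl 3-methylbutanoate
Conditions: TBAF, AcOH (1:1), THF, rt
Reagents that add atoms: none
Why: Fluoride cleavage of the tertiary silyl ether, buffered with acetic acid so that no free alkoxide can attack the neighbouring C3 ester.

Step 16
Reactants: 24 (2S,3S)-2-(2-hydroxypropan-2-yl)-5-[(1R)-1-{[(2R)-2-methylbutanoyl]oxy}ethyl]-2,3-dihydro-1-benzofuran-3-yl 3-methylbutanoate
Product: 25 (2R,3S)-5-[(1R)-1-{[(2R)-2-methylbutanoyl]oxy}ethyl]-2-(prop-1-en-2-yl)-2,3-dihydro-1-benzofuran-3-yl 3-methylbutanoate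
Conditions: Burgess reagent, toluene, 50 °C
Reagents that add atoms: none
Why: Burgess dehydration (syn elimination of the tertiary sulfamate ester); six methyl hydrogens compete with a single C2–H that is deactivated by the ring oxygen, so the 2-propenyl group should form, and C2 is untouched (it now reads R through the priority change).

Step 17
Reactants: 25 (2R,3S)-5-[(1R)-1-{[(2R)-2-methylbutanoyl]oxy}ethyl]-2-(prop-1-en-2-yl)-2,3-dihydro-1-benzofuran-3-yl 3-methylbutanoate
Product: 27 (2R,3S)-5-[(1R)-1-{[(2R)-2-methylbutanoyl]oxy}ethyl]-2-(3-oxoprop-1-en-2-yl)-2,3-dihydro-1-benzofuran-3-yl 3-methylbutanoate, via allylic alcohol 26 (not isolated)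
Conditions: SeO2 (cat.), t-BuOOH, CH2Cl2, rt; then MnO2 on the crude mixture, CH2Cl2, rt
Reagents that add atoms: selenium dioxide, O=[Se]=O; tert-butyl hydroperoxide (terminal oxygen source), CC(C)(C)OO
Why: Riley-type allylic oxidation (ene reaction, then [2,3]-shift) at the methyl group of the 1,1-disubstituted alkene, followed by MnO2 oxidation of the primary allylic alcohol; both stages are neutral, so the base-sensitive enal is released last and without base.

## Compound list

1 | methyl (S)-2,2-dimethyl-1,3-dioxolane-4-carboxylate | COC(=O)[C@@H]1COC(C)(C)O1 | starting material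
2 | (S)-1-(2,2-dimethyl-1,3-dioxolan-4-yl)ethan-1-one | CC(=O)[C@@H]1COC(C)(C)O1 | intermediate
3 | (S)-2-(2,2-dimethyl-1,3-dioxolan-4-yl)propan-2-ol | CC(C)(O)[C@@H]1COC(C)(C)O1 | intermediate
4 | (S)-2,2-dimethyl-4-[2-(triethylsilyloxy)propan-2-yl]-1,3-dioxolane | CC[Si](CC)(CC)OC(C)(C)[C@@H]1COC(C)(C)O1 | intermediate
5 | (S)-3-methyl-3-(triethylsilyloxy)butane-1,2-diol | CC[Si](CC)(CC)OC(C)(C)[C@@H](O)CO | intermediate
6 | (S)-2,2-dibutyl-4-[2-(triethylsilyloxy)propan-2-yl]-1,3,2-dioxastannolane | CC[Si](CC)(CC)OC(C)(C)[C@@H]1CO[Sn](CCCC)(CCCC)O1 | intermediate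
7 | (S)-1-[(4-methoxybenzyl)oxy]-3-methyl-3-(triethylsilyloxy)butan-2-ol | CC[Si](CC)(CC)OC(C)(C)[C@@H](O)COCc1ccc(OC)cc1 | intermediate
8 | trichloroethylene | ClC=C(Cl)Cl | starting material
9 | potassium (S)-1-[(4-methoxybenzyl)oxy]-3-methyl-3-(triethylsilyloxy)butan-2-olate | CC[Si](CC)(CC)OC(C)(C)[C@@H]([O-])COCc1ccc(OC)cc1.[K+] | intermediate
10 | (S)-2-{[(E)-1,2-dichloroethenyl]oxy}-1-[(4-methoxybenzyl)oxy]-3-methyl-3-(triethylsilyloxy)butane | CC[Si](CC)(CC)OC(C)(C)[C@@H](O/C(Cl)=C\Cl)COCc1ccc(OC)cc1 | intermediate
11 | (S)-2-{[(E)-1,2-dichloroethenyl]oxy}-3-methyl-3-(triethylsilyloxy)butan-1-ol | CC[Si](CC)(CC)OC(C)(C)[C@@H](O/C(Cl)=C\Cl)CO | intermediate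
12 | lithium (S)-2-[(chloroethynyl)oxy]-3-methyl-3-(triethylsilyloxy)butan-1-olate | CC[Si](CC)(CC)OC(C)(C)[C@@H](OC#CCl)CO[Li] | intermediate
13 | lithium (S)-2-[(lithioethynyl)oxy]-3-methyl-3-(triethylsilyloxy)butan-1-olate | CC[Si](CC)(CC)OC(C)(C)[C@@H](OC#C[Li])CO[Li] | intermediate
14 | (S)-3-methyl-3-(triethylsilyloxy)-2-[(trimethylsilylethynyl)oxy]-1-(trimethylsilyloxy)butane | CC[Si](CC)(CC)OC(C)(C)[C@@H](OC#C[Si](C)(C)C)CO[Si](C)(C)C | intermediate
15 | (R)-3-methyl-3-(triethylsilyloxy)-2-[(trimethylsilylethynyl)oxy]butanal | CC[Si](CC)(CC)OC(C)(C)[C@@H](OC#C[Si](C)(C)C)C=O | intermediate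
16 | (3S,4S)-5-methyl-5-(triethylsilyloxy)-4-[(trimethylsilylethynyl)oxy]hex-1-yn-3-ol | CC[Si](CC)(CC)OC(C)(C)[C@@H](OC#C[Si](C)(C)C)[C@@H](O)C#C | intermediate
17 | (3S,4S)-5-methyl-5-(triethylsilyloxy)-4-[(trimethylsilylethynyl)oxy]hex-1-yn-3-yl 3-methylbutanoate | CC[Si](CC)(CC)OC(C)(C)[C@@H](OC#C[Si](C)(C)C)[C@@H](OC(=O)CC(C)C)C#C | intermediate
18 | (R)-but-3-yn-2-ol | C#C[C@@H](C)O | starting material
19 | (R)-2-methylbutanoic acid | CC[C@@H](C)C(=O)O | starting material
20 | (R)-but-3-yn-2-yl (R)-2-methylbutanoate | C#C[C@@H](C)OC(=O)[C@H](C)CC | intermediate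
21 | (2S,3S)-5-[(1R)-1-{[(2R)-2-methylbutanoyl]oxy}ethyl]-2-[2-(triethylsilyloxy)propan-2-yl]-7-(trimethylsilyl)-2,3-dihydro-1-benzofuran-3-yl 3-methylbutanoate | CC[Si](CC)(CC)OC(C)(C)[C@H]1Oc2c([Si](C)(C)C)cc([C@@H](C)OC(=O)[C@H](C)CC)cc2[C@@H]1OC(=O)CC(C)C | intermediate
22 | (2S,3S)-7-iodo-5-[(1R)-1-{[(2R)-2-methylbutanoyl]oxy}ethyl]-2-[2-(triethylsilyloxy)propan-2-yl]-2,3-dihydro-1-benzofuran-3-yl 3-methylbutanoate | CC[Si](CC)(CC)OC(C)(C)[C@H]1Oc2c(I)cc([C@@H](C)OC(=O)[C@H](C)CC)cc2[C@@H]1OC(=O)CC(C)C | intermediate
23 | (2S,3S)-5-[(1R)-1-{[(2R)-2-methylbutanoyl]oxy}ethyl]-2-[2-(triethylsilyloxy)propan-2-yl]-2,3-dihydro-1-benzofuran-3-yl 3-methylbutanoate | CC[Si](CC)(CC)OC(C)(C)[C@H]1Oc2ccc([C@@H](C)OC(=O)[C@H](C)CC)cc2[C@@H]1OC(=O)CC(C)C | intermediate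
24 | (2S,3S)-2-(2-hydroxypropan-2-yl)-5-[(1R)-1-{[(2R)-2-methylbutanoyl]oxy}ethyl]-2,3-dihydro-1-benzofuran-3-yl 3-methylbutanoate | CC(C)(O)[C@H]1Oc2ccc([C@@H](C)OC(=O)[C@H](C)CC)cc2[C@@H]1OC(=O)CC(C)C | intermediate
25 | (2R,3S)-5-[(1R)-1-{[(2R)-2-methylbutanoyl]oxy}ethyl]-2-(prop-1-en-2-yl)-2,3-dihydro-1-benzofuran-3-yl 3-methylbutanoate | C=C(C)[C@H]1Oc2ccc([C@@H](C)OC(=O)[C@H](C)CC)cc2[C@@H]1OC(=O)CC(C)C | intermediate
26 | (2R,3S)-2-(3-hydroxyprop-1-en-2-yl)-5-[(1R)-1-{[(2R)-2-methylbutanoyl]oxy}ethyl]-2,3-dihydro-1-benzofuran-3-yl 3-methylbutanoate | C=C(CO)[C@H]1Oc2ccc([C@@H](C)OC(=O)[C@H](C)CC)cc2[C@@H]1OC(=O)CC(C)C | intermediate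
27 | (2R,3S)-5-[(1R)-1-{[(2R)-2-methylbutanoyl]oxy}ethyl]-2-(3-oxoprop-1-en-2-yl)-2,3-dihydro-1-benzofuran-3-yl 3-methylbutanoate | C=C(C=O)[C@H]1Oc2ccc([C@@H](C)OC(=O)[C@H](C)CC)cc2[C@@H]1OC(=O)CC(C)C | target

Total step count: 17. Longest linear sequence: 16 steps (steps 1–10 and 12–17, from 1 to 27); step 11 prepares the second component of the key step.

## Least certain steps

**Step 12 (key step).** What may go wrong: slow oxidative cyclisation at the silylated, oxygen-substituted alkyne, so that 17 dimerises or its alkynyl ether fragments thermally before it reacts, and loss of regiocontrol when 20 inserts. Fallback: set out from 17 and 18 instead of 20. Free propargylic alcohols are among the most reactive third components in these cycloadditions, so the same cycloaddition (Cp*RuCl(cod), or RhCl(PPh3)3 in toluene) would be run with the alcohol to give the benzylic alcohol F1. F1 would then be esterified with 19 (DIC, catalytic DMAP) to come back to the route at 21.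

**Step 5.** What may go wrong: transfer of the triethylsilyl group from the tertiary oxygen to the neighbouring potassium alkoxide 9 (an O-to-O silyl shift), or sluggish addition of the hindered alkoxide, giving a regioisomeric vinyl ether or incomplete conversion. The fallback avoids any alkoxide. It sets out from 7:
- formylation (acetic formic anhydride, pyridine) to the formate F2;
- dichloromethylenation of the formate carbonyl (PPh3, CCl4, THF, 60 °C) to the 2,2-dichlorovinyl ether F3;
- removal of the 4-methoxybenzyl group with DDQ to the alcohol F4;
- the n-BuLi/Me3SiCl sequence of step 7, which converts a 2,2-dichlorovinyl ether into the same lithium alkynyl ether.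

The route is rejoined at 14.

**Step 8.** What may go wrong: attack of the electrophilic chlorosulfonium salt on the electron-rich silyl alkynyl ether, or epimerisation of the α-alkoxy aldehyde by the amine. Fallback: from 14, brief methanolysis of the O–SiMe3 bond (MeOH, catalytic K2CO3, −20 °C; an O–Si bond should be cleaved far faster than the C(sp)–Si bond) to the primary alcohol F5. F5 would then be oxidised with Dess–Martin periodinane buffered with pyridine, an oxidant that is not a carbon electrophile and needs no amine base. The route is rejoined at 15.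

**Step 9.** What may go wrong: poor facial selectivity, because an ethynyl Grignard reagent is small and the alkynyloxy group is an unusual α-substituent. Fallback: from 16 as its mixture with the C3 epimer, oxidation (MnO2 or Dess–Martin periodinane) to the ynone F6, then Corey–Bakshi–Shibata reduction (oxazaborolidine enantiomer chosen for the 3S carbinol, catecholborane, −78 °C). The carbinol is then set by the reagent and not by the substrate; the route is rejoined at 16.

**Step 17.** What may go wrong: ene reaction at C2–H instead of the methyl group, incomplete conversion, or acid-promoted loss of a benzylic ester during a slow selenium oxidation. Fallback: from 25, ene-type allylic chlorination (N-chlorosuccinimide, catalytic PhSeCl, CH2Cl2) to the allylic chloride F7. F7 would then be oxidised with N-methylmorpholine N-oxide (catalytic NaI, MeCN; a Kornblum-type oxidation) directly to 27.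

## Further compounds

F1 | step 12 | (2S,3S)-5-[(1R)-1-hydroxyethyl]-2-[2-(triethylsilyloxy)propan-2-yl]-7-(trimethylsilyl)-2,3-dihydro-1-benzofuran-3-yl 3-methylbutanoate | CC[Si](CC)(CC)OC(C)(C)[C@H]1Oc2c([Si](C)(C)C)cc([C@@H](C)O)cc2[C@@H]1OC(=O)CC(C)C
F2 | step 5 | (S)-1-[(4-methoxybenzyl)oxy]-3-methyl-3-(triethylsilyloxy)butan-2-yl formate | CC[Si](CC)(CC)OC(C)(C)[C@@H](OC=O)COCc1ccc(OC)cc1
F3 | step 5 | (S)-2-[(2,2-dichloroethenyl)oxy]-1-[(4-methoxybenzyl)oxy]-3-methyl-3-(triethylsilyloxy)butane | CC[Si](CC)(CC)OC(C)(C)[C@@H](OC=C(Cl)Cl)COCc1ccc(OC)cc1
F4 | step 5 | (S)-2-[(2,2-dichloroethenyl)oxy]-3-methyl-3-(triethylsilyloxy)butan-1-ol | CC[Si](CC)(CC)OC(C)(C)[C@@H](OC=C(Cl)Cl)CO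
F5 | step 8 | (S)-3-methyl-3-(triethylsilyloxy)-2-[(trimethylsilylethynyl)oxy]butan-1-ol | CC[Si](CC)(CC)OC(C)(C)[C@@H](OC#C[Si](C)(C)C)CO
F6 | step 9 | (R)-5-methyl-5-(triethylsilyloxy)-4-[(trimethylsilylethynyl)oxy]hex-1-yn-3-one | CC[Si](CC)(CC)OC(C)(C)[C@@H](OC#C[Si](C)(C)C)C(=O)C#C
F7 | step 17 | (2R,3S)-2-(3-chloroprop-1-en-2-yl)-5-[(1R)-1-{[(2R)-2-methylbutanoyl]oxy}ethyl]-2,3-dihydro-1-benzofuran-3-yl 3-methylbutanoate | C=C(CCl)[C@H]1Oc2ccc([C@@H](C)OC(=O)[C@H](C)CC)cc2[C@@H]1OC(=O)CC(C)C
A1 | alternative 1 | methyl (2R,3S)-2-(prop-1-en-2-yl)-3-(trimethylsilyloxy)-2,3-dihydro-1-benzofuran-5-carboxylate | C=C(C)[C@H]1Oc2ccc(C(=O)OC)cc2[C@@H]1O[Si](C)(C)C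
A2 | alternative 1 | (4S,5R)-5-(prop-1-en-2-yl)-2,4-bis(trimethylsilyloxy)-4,5-dihydrofuran | C=C(C)[C@H]1OC(O[Si](C)(C)C)=C[C@@H]1O[Si](C)(C)C
A3 | alternative 1 | methyl coumalate (methyl 2-oxo-2H-pyran-5-carboxylate) | COC(=O)C1=COC(=O)C=C1
A4 | alternative 2 | (1R)-1-{(2S,3S)-3-hydroxy-2-[2-(triethylsilyloxy)propan-2-yl]-2,3-dihydro-1-benzofuran-5-yl}ethyl (2R)-2-methylbutanoate | CC[Si](CC)(CC)OC(C)(C)[C@H]1Oc2ccc([C@@H](C)OC(=O)[C@H](C)CC)cc2[C@@H]1O
A5 | alternative 2 | (1R)-1-(3-iodo-4-{[(2R)-3-methyl-1-oxo-3-(triethylsilyloxy)butan-2-yl]oxy}phenyl)ethyl (2R)-2-methylbutanoate | O=C[C@H](Oc1ccc(cc1I)[C@@H](C)OC(=O)[C@H](C)CC)C(C)(C)O[Si](CC)(CC)CC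
A6 | alternative 3 | (1R)-1-[(2R,3S)-3-(tert-butyldimethylsilyloxy)-2-(prop-1-en-2-yl)-2,3-dihydro-1-benzofuran-5-yl]ethyl (2R)-2-methylbutanoate | C=C(C)[C@H]1Oc2ccc([C@@H](C)OC(=O)[C@H](C)CC)cc2[C@@H]1O[Si](C)(C)C(C)(C)C
A7 | alternative 3 | (1R)-1-[(3R,4S)-4-(tert-butyldimethylsilyloxy)-3-hydroxy-2,2-dimethylchroman-6-yl]ethyl (2R)-2-methylbutanoate | CC1(C)Oc2ccc(cc2[C@H](O[Si](C)(C)C(C)(C)C)[C@H]1O)[C@@H](C)OC(=O)[C@H](C)CC
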